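**Retrosynthetic overview**
1. Target 11 ⇐ enone 10 by a substrate-controlled cis 1,2-reduction, which sets the ring carbinol.
2. Enone 10 ⇐ cyclobutanone 7 + alkyne 9 by a diastereotopos-selective nickel-catalysed two-carbon ring expansion (cyclobutanone → cyclohexenone). This one step makes the only ring of the target, puts the acyloxymethyl group on C2 and sets C5.
3. Cyclobutanone 7 ⇐ alkyne 6 + alkene 3 by ruthenium-catalysed alkene–alkyne coupling, which builds the 1,1-disubstituted alkene and the E-alkene of the skipped diene.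
4. 6 ⇐ 3-oxocyclobutanecarboxylic acid 4 (decarboxylative alkynylation); 3 ⇐ (S)-2-methylglycidol 1 (vinyl Grignard opening, acylation); 9 ⇐ propargyl alcohol 8.
5. Ring order: the four-membered ring is bought and the six-membered ring is formed from it in step 6; no other ring is made.

Assumption: the sense of induction of the new catalyst in step 6 cannot be predicted with certainty, so the ligand enantiomer that gives the 5S ring carbon is chosen after screening.

**Step 1**
Reactants: 1 (S)-2-methylglycidol [(S)-(2-methyloxiran-2-yl)methanol]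
Product: 2 (R)-2-methylpent-4-ene-1,2-diol
Conditions: CH2=CHMgBr (3 equiv), CuI (10 mol %), THF, −30 → 0 °C; aq. NH4Cl
Reagents that add atoms: vinylmagnesium bromide, C=C[Mg]Br
Why: Copper-catalysed Grignard opening (SN2) of the 2,2-disubstituted epoxide at its unhindered CH2 terminus leaves the quaternary carbinol carbon untouched, so the S epoxide gives the R diol (the descriptor changes only through the CIP priorities).

**Step 2**
Reactants: 2 (R)-2-methylpent-4-ene-1,2-diol
Product: 3 (R)-2-hydroxy-2-methylpent-4-en-1-yl 2-methylpropanoate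
Conditions: i-PrCOCl (1.05 equiv), 2,4,6-collidine, CH2Cl2, −40 → 0 °C
Reagents that add atoms: 2-methylpropanoyl chloride, CC(C)C(Cl)=O
Why: Chemoselective acylation (nucleophilic acyl substitution), since the primary hydroxyl reacts far faster than the hindered tertiary one and the stereocentre is not involved.

**Step 3**
Reactants: 4 3-oxocyclobutane-1-carboxylic acid
Product: 6 3-ethynylcyclobutan-1-one, via NHPI ester 5 (not isolated)
Conditions: N-hydroxyphthalimide, N,N′-diisopropylcarbodiimide (DIC), DMAP (cat.), CH2Cl2, rt; solvent swap; NiCl2·6H2O (20 mol %), 4,4′-dimethoxy-2,2′-bipyridine (20 mol %), HC≡CZnCl (from HC≡CMgBr + ZnCl2), THF/DMF, rt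
Reagents that add atoms: ethynylmagnesium bromide, C#C[Mg]Br; N-hydroxyphthalimide, O=C1c2ccccc2C(=O)N1O (its atoms stay only in 5)
Why: Nickel-catalysed decarboxylative alkynylation of a redox-active ester (radical decarboxylation, then capture of the cyclobutyl radical by an alkynylnickel species) tolerates the ketone because zinc acetylides do not add to it, and no stereocentre is involved because 6 is achiral.

**Step 4**
Reactants: 6 3-ethynylcyclobutan-1-one (1.3 equiv); 3 (R)-2-hydroxy-2-methylpent-4-en-1-yl 2-methylpropanoate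
Product: 7 (R,E)-2-hydroxy-2-methyl-6-(3-oxocyclobutyl)hepta-3,6-dien-1-yl 2-methylpropanoate
Conditions: [CpRu(MeCN)3]PF6 (10 mol %), acetone, rt
Reagents that add atoms: none
Why: Ruthenium-catalysed alkene–alkyne coupling (Trost formal Alder-ene reaction through a ruthenacyclopentene) forms the C–C bond at the internal alkyne carbon to give the 1,1-disubstituted alkene, and β-hydride elimination gives the E-alkene next to the tertiary carbinol, whose configuration is untouched.

**Step 5**
Reactants: 8 prop-2-yn-1-ol (propargyl alcohol)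
Product: 9 prop-2-yn-1-yl 2-methylpropanoate
Conditions: i-PrCOCl, Et3N, DMAP (cat.), CH2Cl2, 0 °C
Reagents that add atoms: 2-methylpropanoyl chloride, CC(C)C(Cl)=O
Why: Standard acylation of a primary alcohol (nucleophilic acyl substitution).

**Step 6**
Reactants: 7 (R,E)-2-hydroxy-2-methyl-6-(3-oxocyclobutyl)hepta-3,6-dien-1-yl 2-methylpropanoate; 9 prop-2-yn-1-yl 2-methylpropanoate (1.5 equiv)
Product: 10 {(4S)-4-[(R,E)-6-hydroxy-6-methyl-7-(2-methylpropanoyloxy)hepta-1,4-dien-2-yl]-6-oxocyclohex-1-en-1-yl}methyl 2-methylpropanoate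
Conditions: Ni(cod)2 (10 mol %), ANIPE·HCl (acenaphtho-fused imidazolium chloride with two N-[2,6-bis(1-phenylethyl)-4-methylphenyl] groups, 12 mol %, whichever enantiomer delivers 10), NaOtBu (12 mol %), precomplexed in toluene; 7, then 9 by syringe pump over 4 h, 0 °C → rt
Reagents that add atoms: none
Why: Proposed new method: diastereotopos- and regioselective nickel-catalysed insertion of a terminal propargylic ester into a 3-substituted cyclobutanone (four- to six-membered ring expansion); zerovalent nickel carrying the bulky C2-symmetric carbene couples the ketone C=O and the alkyne oxidatively to a spiro oxanickelacyclopentene, the ligand bulk putting the small CH terminus on nickel and the CH2O-acyl-bearing carbon on the carbonyl carbon (ligand-size regiocontrol as in nickel aldehyde–alkyne reductive couplings), then strain-driven β-carbon elimination of one of the two diastereotopic C(O)–CH2 bonds, chosen by the chiral pocket, sets C5 as S under catalyst control and C(sp3)–C(sp2) reductive elimination closes the cyclohexenone; the closest known reaction type is the nickel-catalysed formal [4+2] insertion of internal alkynes into cyclobutanones with achiral ligands and its asymmetric intramolecular alkene variant, whereas a terminal oxygenated alkyne and an intermolecular desymmetrisation have not been shown.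

**Step 7**
Reactants: 10 {(4S)-4-[(R,E)-6-hydroxy-6-methyl-7-(2-methylpropanoyloxy)hepta-1,4-dien-2-yl]-6-oxocyclohex-1-en-1-yl}methyl 2-methylpropanoate
Product: 11 {(4S,6S)-6-hydroxy-4-[(R,E)-6-hydroxy-6-methyl-7-(2-methylpropanoyloxy)hepta-1,4-dien-2-yl]cyclohex-1-en-1-yl}methyl 2-methylpropanoate (CNP0599657.1)
Conditions: NaBH4 (1.1 equiv), CeCl3·7H2O (1.2 equiv), MeOH, −78 °C; aq. NH4Cl
Reagents that add atoms: none
Why: Luche 1,2-reduction, in which hydride attacks the half-chair enone axially with the C5 substituent pseudo-equatorial and so gives the pseudo-equatorial alcohol cis to C5 (1S, as in carvone → cis-carveol), while the cerium salt suppresses conjugate (SN2′) hydride attack on the allylic ester.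

**Compound list**
1 | (S)-2-methylglycidol | C[C@]1(CO)CO1 | starting material
2 | (R)-2-methylpent-4-ene-1,2-diol | C=CC[C@@](C)(O)CO | intermediate
3 | (R)-2-hydroxy-2-methylpent-4-en-1-yl 2-methylpropanoate | C=CC[C@@](C)(O)COC(=O)C(C)C | intermediate
4 | 3-oxocyclobutane-1-carboxylic acid | O=C1CC(C(=O)O)C1 | starting material
5 | 1,3-dioxoisoindolin-2-yl 3-oxocyclobutane-1-carboxylate (NHPI ester, not isolated) | O=C1CC(C(=O)ON2C(=O)c3ccccc3C2=O)C1 | intermediate
6 | 3-ethynylcyclobutan-1-one | C#CC1CC(=O)C1 | intermediate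
7 | (R,E)-2-hydroxy-2-methyl-6-(3-oxocyclobutyl)hepta-3,6-dien-1-yl 2-methylpropanoate | C=C(C/C=C/[C@@](C)(O)COC(=O)C(C)C)C1CC(=O)C1 | intermediate
8 | prop-2-yn-1-ol | C#CCO | starting material
9 | prop-2-yn-1-yl 2-methylpropanoate | C#CCOC(=O)C(C)C | intermediate
10 | {(4S)-4-[(R,E)-6-hydroxy-6-methyl-7-(2-methylpropanoyloxy)hepta-1,4-dien-2-yl]-6-oxocyclohex-1-en-1-yl}methyl 2-methylpropanoate | C=C(C/C=C/[C@@](C)(O)COC(=O)C(C)C)[C@H]1CC=C(COC(=O)C(C)C)C(=O)C1 | intermediate
11 | {(4S,6S)-6-hydroxy-4-[(R,E)-6-hydroxy-6-methyl-7-(2-methylpropanoyloxy)hepta-1,4-dien-2-yl]cyclohex-1-en-1-yl}methyl 2-methylpropanoate | C=C(C/C=C/[C@@](C)(O)COC(=O)C(C)C)[C@H]1CC=C(COC(=O)C(C)C)[C@@H](O)C1 | target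

**Totals**
Total step count: 7. Longest linear sequence: 5 steps (1 → 2 → 4 → 6 → 7).

**Three steps most likely to fail**

Step 6 (the new ring expansion). The risks are oligomerisation of the terminal alkyne on nickel, the opposite alkyne orientation (acyloxymethyl on C3), ionisation of the propargylic or the product allylic ester, and poor discrimination of the diastereotopic C–C bonds. The fallback uses known chemistry, sets out from 3 and comes back to the route at 11; 7 and 10 are bypassed and the ring is made without the cyclobutanone.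
- Cyclohex-2-en-1-one and (triisopropylsilyl)acetylene are joined by rhodium-catalysed asymmetric conjugate alkynylation ([Rh(OAc)(C2H4)2]2, the DTBM-SEGPHOS enantiomer that gives the S ketone, dioxane, 80 °C) to give (S)-3-[(triisopropylsilyl)ethynyl]cyclohexan-1-one F1.
- Claisen formylation (NaH, HCO2Et) at the less hindered C6 gives (S)-2-(hydroxymethylene)-5-[(triisopropylsilyl)ethynyl]cyclohexan-1-one F2.
- DDQ dehydrogenation gives (S)-6-oxo-4-[(triisopropylsilyl)ethynyl]cyclohex-1-ene-1-carbaldehyde F3.
- F3 is reduced at once at both carbonyl groups under Luche conditions (NaBH4, CeCl3·7H2O, MeOH, −78 °C) to (1S,5S)-2-(hydroxymethyl)-5-[(triisopropylsilyl)ethynyl]cyclohex-2-en-1-ol F4.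
- Selective acylation of the primary alcohol (i-PrCOCl, collidine, −40 °C) gives {(4S,6S)-6-hydroxy-4-[(triisopropylsilyl)ethynyl]cyclohex-1-en-1-yl}methyl 2-methylpropanoate F5.
- Buffered fluoride (TBAF/AcOH, THF) removes the silyl group to give [(4S,6S)-4-ethynyl-6-hydroxycyclohex-1-en-1-yl]methyl 2-methylpropanoate F6.
- Ruthenium-catalysed alkene–alkyne coupling of F6 with 3 under the conditions of step 4 gives 11.

Step 4 (alkene–alkyne coupling). The risk is that the α-branched alkyne gives too much of the linear isomer, which is hard to separate. The fallback sets out from 6 (and from 1 for the partner) and comes back at 7.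
- Markovnikov addition of HI to 6 (NaI, Me3SiCl, H2O, MeCN) gives 3-(1-iodovinyl)cyclobutan-1-one F7.
- Stille coupling with allyltributylstannane (Pd(PPh3)4, CuI, DMF) gives 3-(penta-1,4-dien-2-yl)cyclobutan-1-one F8.
- Separately, 1 is homologated by one carbon with dimethylsulfonium methylide (Me3S+ I−, n-BuLi, THF) to (R)-2-methylbut-3-ene-1,2-diol F9.
- F9 is acylated at the primary hydroxyl (i-PrCOCl, collidine) to (R)-2-hydroxy-2-methylbut-3-en-1-yl 2-methylpropanoate F10.
- E-selective cross-metathesis of F8 with excess F10 (second-generation Hoveyda–Grubbs catalyst, CH2Cl2, 40 °C) takes place only at the monosubstituted alkene of F8 and gives 7.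

Step 3 (decarboxylative alkynylation). The risks are the volatility of 6 and side reactions of the ketone or of the acetylide under nickel catalysis. The fallback sets out from 4 and comes back at 6.
- 4 is converted into the NHPI ester 5, which is now isolated.
- Visible-light reductive decarboxylative alkynylation of 5 with phenyl [(triisopropylsilyl)ethynyl] sulfone (Ru(bpy)3Cl2, Hantzsch ester, i-Pr2NEt, blue LEDs; radical addition to the alkynyl sulfone and loss of sulfinate) gives the non-volatile 3-[(triisopropylsilyl)ethynyl]cyclobutan-1-one F11.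
- Buffered desilylation (TBAF/AcOH, THF, 0 °C) gives 6, which is used as a solution.

**Further compounds**
F1 | step 6 | (S)-3-[(triisopropylsilyl)ethynyl]cyclohexan-1-one | O=C1CCC[C@H](C#C[Si](C(C)C)(C(C)C)C(C)C)C1
F2 | step 6 | (S)-2-(hydroxymethylene)-5-[(triisopropylsilyl)ethynyl]cyclohexan-1-one | O=C1C(=CO)CC[C@H](C#C[Si](C(C)C)(C(C)C)C(C)C)C1
F3 | step 6 | (S)-6-oxo-4-[(triisopropylsilyl)ethynyl]cyclohex-1-ene-1-carbaldehyde | O=CC1=CC[C@H](C#C[Si](C(C)C)(C(C)C)C(C)C)CC1=O
F4 | step 6 | (1S,5S)-2-(hydroxymethyl)-5-[(triisopropylsilyl)ethynyl]cyclohex-2-en-1-ol | OCC1=CC[C@H](C#C[Si](C(C)C)(C(C)C)C(C)C)C[C@@H]1O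
F5 | step 6 | {(4S,6S)-6-hydroxy-4-[(triisopropylsilyl)ethynyl]cyclohex-1-en-1-yl}methyl 2-methylpropanoate | CC(C)C(=O)OCC1=CC[C@H](C#C[Si](C(C)C)(C(C)C)C(C)C)C[C@@H]1O
F6 | step 6 | [(4S,6S)-4-ethynyl-6-hydroxycyclohex-1-en-1-yl]methyl 2-methylpropanoate | CC(C)C(=O)OCC1=CC[C@H](C#C)C[C@@H]1O
F7 | step 4 | 3-(1-iodovinyl)cyclobutan-1-one | C=C(I)C1CC(=O)C1
F8 | step 4 | 3-(penta-1,4-dien-2-yl)cyclobutan-1-one | C=CCC(=C)C1CC(=O)C1
F9 | step 4 | (R)-2-methylbut-3-ene-1,2-diol | C=C[C@@](C)(O)CO
F10 | step 4 | (R)-2-hydroxy-2-methylbut-3-en-1-yl 2-methylpropanoate | C=C[C@@](C)(O)COC(=O)C(C)C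
F11 | step 3 | 3-[(triisopropylsilyl)ethynyl]cyclobutan-1-one | O=C1CC(C#C[Si](C(C)C)(C(C)C)C(C)C)C1
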